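Compound numbers: 1–11 as defined in the steps and the compound list; the target is 11.

## The problem

The target, 5,6'-dihydroxy-6,7,2',3',4'-pentamethoxyflavone (11), is a 2-aryl-4H-chromen-4-one: ring A (C5–C8) is fused to the pyranone ring C, and ring B is attached at C2 through the C2–C1' bond. There is no stereocentre, so the task is one of connectivity and of sorting seven oxygen substituents into two free phenols (O5, O6') and five methyl ethers. C1' is flanked by the 2'-methoxy group and the 6'-hydroxyl, so every bond made to it is doubly ortho-hindered, and ring B carries an oxygen ortho to C1' that could compete with the ring A oxygen when ring C is closed. Both aromatic rings are very electron-rich: they oxidise readily to quinones and are open to electrophiles at C8 and C5'. Once O5 is free, a 6'-hydroxyflavone can also open and reclose through the ring B oxygen under hot acid or base, so the last operations must be cold and short. Of the six methoxy groups present late in the route, only the one on C5 lies peri to the C4 carbonyl, which offers a chelation handle for freeing exactly that phenol. Two features make a short route possible. C2 is a carbonyl-level carbon between C3 (the methyl carbon of a ring A acetophenone) and C1', so it can be supplied as carbon monoxide. Rings A and B are both 3,4,5-trimethoxyphenol units substituted at their one kind of open position, so a single commercial phenol serves both halves and bromination marks C1' without any regiochemical choice.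

## Retrosynthesis

**11 from 10.** The last disconnection removes two O-protecting groups: the benzyl group on O6' and the methyl group on O5 of 2-[2-(benzyloxy)-4,5,6-trimethoxyphenyl]-5,6,7-trimethoxy-4H-chromen-4-one (10). Carrying a free or separately protected 5-oxygen through the route would require an unsymmetrical ring A ketone that cannot be made from 3,4,5-trimethoxyphenol (1) in one step. A methyl group on O6' could not be told apart from the one on O2'. In 10 every oxygen is capped and the molecule is robust. The forward step must cleave one methyl ether out of six, relying on the boron chelate between O5 and the C4 carbonyl, and must keep the released benzyl cation off the electron-rich rings.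

**10 from 9.** Cutting the O1–C2 bond opens ring C to 1-[2-(benzyloxy)-4,5,6-trimethoxyphenyl]-3-(2-hydroxy-4,5,6-trimethoxyphenyl)propane-1,3-dione (9). A diketone is already at the oxidation level of the flavone, whereas a chalcone precursor would need an oxidant in the presence of two oxidisable rings. Only the ring A phenol of 9 is free. The two aryl groups of 9 also have the same oxygenation pattern, so closure through either oxygen would give the same ring system. The forward step is a dehydration onto a carbonyl that bears a doubly ortho-substituted aryl group, and it should leave the benzyl ether in place.

**9 from 3, 6 and 7 (key disconnection).** Both bonds to C2 are cut, C1'–C2 and C2–C3, and C2 becomes carbon monoxide (7). The partners are 1-(2-hydroxy-4,5,6-trimethoxyphenyl)ethan-1-one (3) and 1-(benzyloxy)-2-bromo-3,4,5-trimethoxybenzene (6). The classical cut of C2–C3 alone would need the ring B acid chloride, two more steps from 6, and an isolated ester. Joining C1' to C2 of an intact chromone would meet the double ortho hindrance directly. Here CO insertion moves the palladium one atom away from the crowded carbon before the new C–C bond forms. Three simple components replace a 28-carbon diketone. The forward reaction needs oxidative addition into an electron-rich, hindered C–Br bond under CO, and delivery of the aroyl group to the methyl carbon of 3, either directly or through the transient aryl ester 8 followed by an oxygen-to-carbon acyl shift.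

**6 from 5, and 5 from 1 and 4.** The C–Br bond of 6 is cut to give 5-(benzyloxy)-1,2,3-trimethoxybenzene (5), and the O–benzyl bond of 5 is cut to give 1 and benzyl bromide (4). Brominating the ether and not the free phenol avoids oxidation of 1 to a quinone. The two open positions of 5 are equivalent, so only over-bromination has to be controlled. The benzyl group keeps the ring B oxygen out of the palladium chemistry and is removed in the final step by the reagent that is needed there anyway.

**3 from 1 and 2.** The aryl–acyl bond (C4a–C4 of the flavone) is cut, giving 1 and acetic acid (2). Ortho C-acetylation of the phenol with BF3 has only one kind of position to attack and leaves the hydroxyl free, which later becomes O1 of ring C.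

## Roads not taken

Alternative 1: The cut is the C2–C1' bond alone, made intramolecularly through an ester tether between a C3 carboxyl group and the ring B oxygen. 5,6,7-Trimethoxy-4-oxo-4H-chromene-3-carboxylic acid A1 (from 3 by Vilsmeier formylation–cyclisation and oxidation at the formyl stage) would be esterified with 2-bromo-3,4,5-trimethoxyphenol A2 to give 2-bromo-3,4,5-trimethoxyphenyl 5,6,7-trimethoxy-4-oxo-4H-chromene-3-carboxylate A3. Pd(OAc)2 with PCy3 and K2CO3 would then insert into the C–Br bond, metalate the chromone C2–H and close a six-membered lactone, giving hexamethoxy-6H,7H-chromeno[4,3-b]chromene-6,7-dione A4, the flavone whose C3 carboxyl is lactonised onto O6'.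
- Merits: the hindered bond is formed intramolecularly, O6' emerges without a separate protecting group, and no gas is handled. On the steric problem this road is at least as good as the chosen one.
- Weak points: A3 is an activated aryl ester of a chromone with an electrophilic C2, and carbonate at high temperature can cleave the ester or open the pyranone before the C–H arylation occurs. After A4, the lactone must be opened with hydroxide, which also attacks chromones at C2. The freed 3-carboxylic acid must then be removed by heating, and the 5-O-methyl group must still be cleaved.
- Comparison: roughly eight steps against six. The chosen plan sets against the intramolecular advantage a carbon skeleton assembled in one operation with nothing to excise afterwards.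

Alternative 2: Ring A is built last by cutting C4a–C5 and C8–C8a. 2-[2-(Benzyloxy)-4,5,6-trimethoxyphenyl]-4H-pyran-4-one A5 would be activated by Me3SiOTf and attacked at its unsubstituted C6 by the terminal carbon of 3,4-dimethoxy-2-(trimethylsilyloxy)furan A6 (forming C8–C8a). The resulting silyl enol ether would close onto the former furan C2 (forming C4a–C5). CF3CO2H would then open the oxygen bridge and dehydrate to 2-[2-(benzyloxy)-4,5,6-trimethoxyphenyl]-5-hydroxy-6,7-dimethoxy-4H-chromen-4-one A7.
- Merits: the 5-hydroxyl is formed free and already distinguished from the methoxy groups, so A7 is one debenzylation from 11 and no chelation-controlled demethylation is needed. In the endgame this road is better than the chosen one.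
- Weak points: A5 still contains the hindered aryl–carbon bond and would have to be made from 6 in several steps, so the steric problem is moved and not solved. A6 comes from a tetronic acid derivative that is not a commodity. The pyranone has two electrophilic positions and the furan two ways to orient. This kind of benzannulation on a 2-aryl-4-pyranone with a doubly oxygenated furan would be a new method with no close precedent. The economy of drawing both rings from 1 is lost.
- Comparison: the chosen plan sets against the cleaner endgame a key step of an established reaction class and building blocks one or two steps from a single phenol.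

Alternative 3: Both aryl–carbonyl bonds, C4–C4a and C2–C1', are cut at once. Malonyl dichloride A8 with SnCl4 would acylate two molecules of 5 at the position between the benzyloxy and methoxy groups to give 1,3-bis[2-(benzyloxy)-4,5,6-trimethoxyphenyl]propane-1,3-dione A9. Double debenzylation, acid closure and 5-O-demethylation would lead to 11.
- Merits: this is the shortest road on paper, about four steps from 1 and 4. It needs no palladium and no CO, and the acylation has no regiochemical ambiguity. In step count and cost it beats the chosen plan.
- Weak points: after the first acylation the remaining acid chloride sits beside a benzyl ether that SnCl4 can cleave with chelation assistance. The freed oxygen would close onto the acid chloride to give a 4-hydroxycoumarin, the usual fate of malonyl dichloride with phenol ethers. The second acylation is intermolecular at a crowded position and must outrun that ring closure. A8 also forms ketenes and oligomers, and the diketone product binds the Lewis acid.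
- Comparison: the chosen plan makes the same two bonds to the central three-carbon unit without a free acid chloride next to a ketone and with a Lewis-acid-free C–C bond formation. It keeps most of the symmetry advantage, since both halves still come from 1.

Key step: step 4

Assumption: diketone 9 is written in its keto form although it should exist largely as the chelated enol; the tautomers are treated as one compound and all converge in step 5.

## Route

Step 1
Reactants: 1 3,4,5-trimethoxyphenol; 2 acetic acid
Product: 3 1-(2-hydroxy-4,5,6-trimethoxyphenyl)ethan-1-one
Conditions: BF3·OEt2, AcOH (2, as solvent), 90 °C; then H2O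
Reagents that add atoms: none
Why: BF3-mediated ortho C-acetylation of a phenol (Friedel–Crafts/Fries type); the two open positions of 1 are equivalent, the aryl ketone formed is deactivated towards a second acylation, and the hydroxyl stays free for its later role as O1.

Step 2
Reactants: 1 3,4,5-trimethoxyphenol; 4 benzyl bromide
Product: 5 5-(benzyloxy)-1,2,3-trimethoxybenzene
Conditions: K2CO3, DMF, rt
Reagents that add atoms: none
Why: Williamson O-alkylation of the phenoxide with a benzylic bromide; capping the phenol first removes the risk of quinone formation in the bromination that follows.

Step 3
Reactants: 5 5-(benzyloxy)-1,2,3-trimethoxybenzene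
Product: 6 1-(benzyloxy)-2-bromo-3,4,5-trimethoxybenzene
Conditions: NBS (1.0 equiv), MeCN, 0 °C to rt, dark
Reagents that add atoms: N-bromosuccinimide, O=C1CCC(=O)N1Br
Why: Electrophilic aromatic bromination of an activated aryl ether; the two open ring positions are equivalent, each ortho and para to donor oxygens, and one equivalent of reagent in a polar solvent without light should stop at the monobromide and leave the benzylic CH2 alone.

Step 4
Reactants: 3 1-(2-hydroxy-4,5,6-trimethoxyphenyl)ethan-1-one; 6 1-(benzyloxy)-2-bromo-3,4,5-trimethoxybenzene; 7 carbon monoxide
Product: 9 1-[2-(benzyloxy)-4,5,6-trimethoxyphenyl]-3-(2-hydroxy-4,5,6-trimethoxyphenyl)propane-1,3-dione, via aryl ester 8 (not isolated)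
Conditions: Pd(OAc)2 (5 mol %), Xantphos (6 mol %), CO (1 atm), Cs2CO3 (3 equiv), 1,4-dioxane, 100 °C; then aq NH4Cl
Reagents that add atoms: none
Why: Pd(OAc)2 is reduced in the flask to zerovalent palladium, which, held by Xantphos, inserts into the C1'–Br bond of 6. CO then inserts into the aryl–palladium bond, which is favoured because it moves the metal one atom away from the two ortho oxygen substituents, and the wide bite angle of Xantphos stabilises the acylpalladium intermediate ArCO–PdBr(Xantphos) and speeds its reductive elimination. Under Cs2CO3 ketone 3 is present mainly as its phenoxide, which is expected to take the aroyl group at oxygen to give ester 8; the same base then enolises the acetyl group and moves the aroyl group to the methyl carbon by an intramolecular Baker–Venkataraman 1,5-acyl shift, while any transfer directly to the enolate carbon gives 9 at once, so both paths end in the diketonate of 9. The closest known reaction type is the palladium-catalysed carbonylative alpha-arylation of ketones with aryl bromides to 1,3-diketones, including its use with 2-hydroxyacetophenones on the way to flavones. The step forms C1'–C2 and C2–C3, closes no ring and creates no stereocentre. It needs carbonylative and not direct alpha-arylation, which the doubly ortho-substituted arylpalladium and the CO atmosphere secure. It needs a single acylation, which the stable chelated diketonate and the 1:1 stoichiometry secure, and no participation of the ring B oxygen, which the benzyl ether secures.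

Step 5
Reactants: 9 1-[2-(benzyloxy)-4,5,6-trimethoxyphenyl]-3-(2-hydroxy-4,5,6-trimethoxyphenyl)propane-1,3-dione
Product: 10 2-[2-(benzyloxy)-4,5,6-trimethoxyphenyl]-5,6,7-trimethoxy-4H-chromen-4-one
Conditions: NaOAc, AcOH, 110 °C
Reagents that add atoms: none
Why: Cyclodehydration of a 1-(2-hydroxyaryl)-1,3-diketone, the closing stage of the Baker–Venkataraman flavone synthesis: the ring A phenol adds to the C2 carbonyl (6-exo-trig) and the hemiketal loses water to the aromatic pyranone. Buffered acetic acid should spare the benzyl ether, and because both aryl groups carry the same oxygenation pattern even its loss could not divert the closure to a different ring system.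

Step 6
Reactants: 10 2-[2-(benzyloxy)-4,5,6-trimethoxyphenyl]-5,6,7-trimethoxy-4H-chromen-4-one
Product: 11 5-hydroxy-2-(2-hydroxy-4,5,6-trimethoxyphenyl)-6,7-dimethoxy-4H-chromen-4-one (5,6'-dihydroxy-6,7,2',3',4'-pentamethoxyflavone)
Conditions: BCl3 (excess), C6HMe5, CH2Cl2, −78 to 0 °C; then MeOH, H2O
Reagents that add atoms: none
Why: Lewis acid ether cleavage: BCl3 removes the aryl benzyl ether at low temperature, with the benzyl cation trapped by pentamethylbenzene, and on warming demethylates only the 5-methoxy group, whose oxygen forms a six-membered boron chelate with the C4 carbonyl. The other five methyl ethers lack this assistance, and the cold, brief treatment avoids ring opening of the product.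

## Compound list

1 | 3,4,5-trimethoxyphenol | COc1cc(O)cc(OC)c1OC | starting material
2 | acetic acid | CC(=O)O | starting material
3 | 1-(2-hydroxy-4,5,6-trimethoxyphenyl)ethan-1-one | CC(=O)c1c(O)cc(OC)c(OC)c1OC | intermediate
4 | benzyl bromide | BrCc1ccccc1 | starting material
5 | 5-(benzyloxy)-1,2,3-trimethoxybenzene | COc1cc(OCc2ccccc2)cc(OC)c1OC | intermediate
6 | 1-(benzyloxy)-2-bromo-3,4,5-trimethoxybenzene | COc1cc(OCc2ccccc2)c(Br)c(OC)c1OC | intermediate
7 | carbon monoxide | [C-]#[O+] | starting material
8 | 2-acetyl-3,4,5-trimethoxyphenyl 2-(benzyloxy)-4,5,6-trimethoxybenzoate | CC(=O)c1c(OC(=O)c2c(OCc3ccccc3)cc(OC)c(OC)c2OC)cc(OC)c(OC)c1OC | intermediate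
9 | 1-[2-(benzyloxy)-4,5,6-trimethoxyphenyl]-3-(2-hydroxy-4,5,6-trimethoxyphenyl)propane-1,3-dione | COc1cc(O)c(C(=O)CC(=O)c2c(OCc3ccccc3)cc(OC)c(OC)c2OC)c(OC)c1OC | intermediate
10 | 2-[2-(benzyloxy)-4,5,6-trimethoxyphenyl]-5,6,7-trimethoxy-4H-chromen-4-one | COc1cc(OCc2ccccc2)c(-c2cc(=O)c3c(OC)c(OC)c(OC)cc3o2)c(OC)c1OC | intermediate
11 | 5-hydroxy-2-(2-hydroxy-4,5,6-trimethoxyphenyl)-6,7-dimethoxy-4H-chromen-4-one | COc1cc(O)c(-c2cc(=O)c3c(O)c(OC)c(OC)cc3o2)c(OC)c1OC | target

## Step count and risks

Total step count: 6. Longest linear sequence: 5 steps (1 to 5 to 6 to 9 to 10 to 11, steps 2–6); step 1 lies on the one-step branch to 3.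

**Step 4 (key step).** The most likely failure is a catalytic cycle that does not turn over. Oxidative addition of zerovalent palladium into the electron-rich, doubly ortho-substituted C–Br bond is slow, and CO competes for the metal, so recovery or simple reduction of the bromide may dominate. The sequence may also stall at the ester stage if the carbonate is too weak to drive the acyl shift. The fallback is the classical Baker–Venkataraman sequence without palladium. From 6, bromine–lithium exchange with n-BuLi in THF at −78 °C and quenching with CO2 would give 2-(benzyloxy)-4,5,6-trimethoxybenzoic acid F1. Oxalyl chloride with catalytic DMF would convert it into 2-(benzyloxy)-4,5,6-trimethoxybenzoyl chloride F2, which would acylate the phenol of 3 in pyridine. This re-enters the route at ester 8, now isolated, and KOH in pyridine at 50 °C would shift the aroyl group to carbon to give 9.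

**Step 6.** The risk is loss of chemoselectivity. Once O5 is bound to boron, the neighbouring 6-methoxy group can be cleaved through a cyclic borate if the mixture is warmed too far. The benzyl cation may alkylate C8 or C5' if scavenging is incomplete, while temperatures low enough for selectivity may leave the 5-methyl ether partly intact. The fallback separates the two tasks and removes the benzyl group reductively. From 10, hydrogenolysis with H2 over Pd/C in EtOAc would give 2-(2-hydroxy-4,5,6-trimethoxyphenyl)-5,6,7-trimethoxy-4H-chromen-4-one F3. AlCl3 in MeCN, a reagent that acts only on the carbonyl-chelated methoxy group, would then return the route at 11.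

**Step 5.** The risk is incomplete closure onto the C2 carbonyl, which is twisted and shielded by the doubly ortho-substituted ring B. Stalling at the hemiketal stage or loss of the benzyl ether under more forcing acid could also occur. The fallback deprotects before closing and uses the symmetry of the system. From 9, hydrogenolysis (H2, Pd/C) would give 1,3-bis(2-hydroxy-4,5,6-trimethoxyphenyl)propane-1,3-dione F4, which can be cyclised with catalytic H2SO4 in hot AcOH without concern for a protecting group, since closure through either phenol gives the same hydroxyflavone F3. Demethylation of F3 at O5 with AlCl3 in MeCN, as in the fallback to step 6, would bring the route back at 11.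

## Further compounds

F1 | step 4 | 2-(benzyloxy)-4,5,6-trimethoxybenzoic acid | COc1cc(OCc2ccccc2)c(C(=O)O)c(OC)c1OC
F2 | step 4 | 2-(benzyloxy)-4,5,6-trimethoxybenzoyl chloride | COc1cc(OCc2ccccc2)c(C(=O)Cl)c(OC)c1OC
F3 | step 6 | 2-(2-hydroxy-4,5,6-trimethoxyphenyl)-5,6,7-trimethoxy-4H-chromen-4-one | COc1cc(O)c(-c2cc(=O)c3c(OC)c(OC)c(OC)cc3o2)c(OC)c1OC
F4 | step 5 | 1,3-bis(2-hydroxy-4,5,6-trimethoxyphenyl)propane-1,3-dione | COc1cc(O)c(C(=O)CC(=O)c2c(O)cc(OC)c(OC)c2OC)c(OC)c1OC
A1 | alternative 1 | 5,6,7-trimethoxy-4-oxo-4H-chromene-3-carboxylic acid | COc1cc2occ(C(=O)O)c(=O)c2c(OC)c1OC
A2 | alternative 1 | 2-bromo-3,4,5-trimethoxyphenol | COc1cc(O)c(Br)c(OC)c1OC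
A3 | alternative 1 | 2-bromo-3,4,5-trimethoxyphenyl 5,6,7-trimethoxy-4-oxo-4H-chromene-3-carboxylate | COc1cc2occ(C(=O)Oc3cc(OC)c(OC)c(OC)c3Br)c(=O)c2c(OC)c1OC
A4 | alternative 1 | hexamethoxy-6H,7H-chromeno[4,3-b]chromene-6,7-dione (5,6,7,2',3',4'-hexamethoxyflavone with its C3 carboxyl lactonised onto O6') | COc1cc2c(c(OC)c1OC)c(=O)c1c(o2)-c2c(OC)c(OC)c(OC)cc2OC1=O
A5 | alternative 2 | 2-[2-(benzyloxy)-4,5,6-trimethoxyphenyl]-4H-pyran-4-one | COc1cc(OCc2ccccc2)c(-c2cc(=O)cco2)c(OC)c1OC
A6 | alternative 2 | 3,4-dimethoxy-2-(trimethylsilyloxy)furan | COc1coc(O[Si](C)(C)C)c1OC
A7 | alternative 2 | 2-[2-(benzyloxy)-4,5,6-trimethoxyphenyl]-5-hydroxy-6,7-dimethoxy-4H-chromen-4-one | COc1cc(OCc2ccccc2)c(-c2cc(=O)c3c(O)c(OC)c(OC)cc3o2)c(OC)c1OC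
A8 | alternative 3 | malonyl dichloride | O=C(Cl)CC(=O)Cl
A9 | alternative 3 | 1,3-bis[2-(benzyloxy)-4,5,6-trimethoxyphenyl]propane-1,3-dione | COc1cc(OCc2ccccc2)c(C(=O)CC(=O)c2c(OCc3ccccc3)cc(OC)c(OC)c2OC)c(OC)c1OC
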